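The route rests on disconnecting the tetrasubstituted C5=C10 double bond of the cyclohexene ring (eudesmane numbering: C10 carries the methyl group, C5 the side chain). Ring-closing metathesis of two 1,1-disubstituted olefins builds the carbocycle and its only ring alkene in one operation on the complete, correctly oxidised skeleton; the cis relationship of the two arms on the γ-lactone ring (C7, C8) holds them together, and the lactone methylene cannot interfere. The precursor is a cis-β,γ-disubstituted α-methylene-γ-butyrolactone bearing a 2-methylallyl group at C8 and, at C7, the 2-methylidene-alkyl arm with the C6 isovalerate. Its stereotriad comes from an Evans syn aldol and an Evans–Tishchenko reduction; C4 comes from (S)-citronellal.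

Key step: step 12

Remark on locants: C4 = side-chain stereocentre, C5/C10 = ring olefin carbons, C6 = acyloxy carbon, C7 = ring-fusion carbon bonded to the lactone α-carbon C11, C8 = ring-fusion carbon bonded to the lactone oxygen, C9 = ring CH2.
Remark on a starting material: 3-bromobut-3-enoic acid (8) is taken as a purchasable building block; otherwise it is made from 2,3-dibromopropene by cyanide displacement and nitrile hydrolysis.

Step 1
Reactants: 1 (S)-citronellal
Product: 2 (6S)-8,8-dimethoxy-2,6-dimethyloct-2-ene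
Conditions: HC(OMe)3, MeOH, PPTS (cat.), 0 °C → rt
Reagents that add atoms: trimethyl orthoformate, COC(OC)OC
Why: Acid-catalysed acetal formation with the orthoformate as dehydrating partner masks the aldehyde for the ozonolysis under conditions mild enough to avoid the carbonyl-ene cyclisation of citronellal, and C4 is not touched.

Step 2
Reactants: 2 (6S)-8,8-dimethoxy-2,6-dimethyloct-2-ene
Product: 4 (4S)-6,6-dimethoxy-4-methylhexan-1-ol, via (4S)-6,6-dimethoxy-4-methylhexanal 3 (not isolated)
Conditions: O3, CH2Cl2/MeOH, −78 °C; then NaBH4, −78 °C → rt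
Reagents that add atoms: ozone, [O-][O+]=O
Why: Ozonolysis cleaves the only C=C bond and borohydride reduces the resulting aldehyde 3 (and the peroxidic co-product) in the same flask, so that the future terminal hydroxyl of the side chain appears while the acetal stays intact (ozonolysis with reductive work-up).

Step 3
Reactants: 4 (4S)-6,6-dimethoxy-4-methylhexan-1-ol
Product: 5 tert-butyl{[(4S)-6,6-dimethoxy-4-methylhexyl]oxy}diphenylsilane
Conditions: TBDPSCl, imidazole, CH2Cl2, 0 °C → rt
Reagents that add atoms: tert-butyl(chloro)diphenylsilane, CC(C)(C)[Si](Cl)(c1ccccc1)c1ccccc1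
Why: Silylation of the primary alcohol gives a TBDPS ether that should survive the acidic, Lewis-acidic, organometallic and transition-metal steps that follow (silyl ether protection).

Step 4
Reactants: 5 tert-butyl{[(4S)-6,6-dimethoxy-4-methylhexyl]oxy}diphenylsilane
Product: 6 (3S)-6-[(tert-butyldiphenylsilyl)oxy]-3-methylhexanal
Conditions: p-TsOH·H2O (cat.), acetone/H2O, rt
Reagents that add atoms: water, O
Why: Dimethyl acetals hydrolyse under mild aqueous acid that leaves a TBDPS ether untouched (acetal hydrolysis).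

Step 5
Reactants: 6 (3S)-6-[(tert-butyldiphenylsilyl)oxy]-3-methylhexanal
Product: 7 (3S)-6-[(tert-butyldiphenylsilyl)oxy]-3-methyl-2-methylidenehexanal
Conditions: aq. CH2O (37 %), pyrrolidine (10 mol %), EtCO2H (10 mol %), i-PrOH, 45 °C
Reagents that add atoms: formaldehyde, C=O
Why: Amine-catalysed Mannich condensation with formaldehyde followed by elimination of the amine gives the 2-substituted acrolein (organocatalytic α-methylenation of an aldehyde), and the neighbouring C4 stereocentre is not enolisable in substrate, enamine or product.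

Step 6
Reactants: 8 3-bromobut-3-enoic acid; 9 (4S)-4-benzyl-1,3-oxazolidin-2-one
Product: 12 (4S)-4-benzyl-3-(3-bromobut-3-enoyl)-1,3-oxazolidin-2-one, via 3-bromobut-3-enoyl chloride 10 (not isolated), via lithium oxazolidinide 11 (not isolated)
Conditions: 8, (COCl)2, DMF (cat.), CH2Cl2, 0 °C → rt; 9, n-BuLi, THF, −78 °C; then 10 added, −78 → 0 °C
Reagents that add atoms: none
Why: N-Acylation of the lithiated auxiliary by the acid chloride at −78 °C is fast and non-equilibrating, which should keep the β,γ-double bond from moving into conjugation (acylation of an Evans oxazolidinone).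

Step 7
Reactants: 12 (4S)-4-benzyl-3-(3-bromobut-3-enoyl)-1,3-oxazolidin-2-one; 7 (3S)-6-[(tert-butyldiphenylsilyl)oxy]-3-methyl-2-methylidenehexanal
Product: 14 (4S)-4-benzyl-3-[(2S,3S,5S)-2-(1-bromoethenyl)-8-[(tert-butyldiphenylsilyl)oxy]-3-hydroxy-5-methyl-4-methylideneoctanoyl]-1,3-oxazolidin-2-one, via dibutylboron Z-enolate 13 (not isolated)
Conditions: Bu2BOTf, i-Pr2NEt, CH2Cl2, −78 → 0 °C; then 7, −78 → 0 °C; aq. NaH2PO4/Na2HPO4 (pH 7), MeOH, H2O2, 0 °C
Reagents that add atoms: none
Why: Evans syn aldol reaction: the Z-boron enolate 13 adds to enal 7 through a Zimmerman–Traxler chair on the enolate face away from the benzyl group, which sets C7 and C6 syn in the required absolute sense, while the vinyl bromide and the 1,1-disubstituted olefin of 7 stay passive.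

Step 8
Reactants: 14 (4S)-4-benzyl-3-[(2S,3S,5S)-2-(1-bromoethenyl)-8-[(tert-butyldiphenylsilyl)oxy]-3-hydroxy-5-methyl-4-methylideneoctanoyl]-1,3-oxazolidin-2-one
Product: 15 (2S,3S,5S)-2-(1-bromoethenyl)-8-[(tert-butyldiphenylsilyl)oxy]-3-hydroxy-N-methoxy-N,5-dimethyl-4-methylideneoctanamide
Conditions: MeONHMe·HCl, AlMe3, CH2Cl2, −20 → 0 °C; aq. potassium sodium tartrate
Reagents that add atoms: N,O-dimethylhydroxylamine hydrochloride, CNOC.Cl
Why: Transamination with the aluminium amide made from AlMe3 and the hydroxylamine salt, assisted by the free C6 hydroxyl, releases the auxiliary and should give the Weinreb amide without loss of the C7 configuration (Weinreb amide formation).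

Step 9
Reactants: 15 (2S,3S,5S)-2-(1-bromoethenyl)-8-[(tert-butyldiphenylsilyl)oxy]-3-hydroxy-N-methoxy-N,5-dimethyl-4-methylideneoctanamide; 16 (2-methylprop-2-en-1-yl)magnesium chloride
Product: 17 (5S,6S,8S)-5-(1-bromoethenyl)-11-[(tert-butyldiphenylsilyl)oxy]-6-hydroxy-2,8-dimethyl-7-methylideneundec-1-en-4-one
Conditions: 16 (3 equiv), THF, −78 °C; sat. aq. NH4Cl at −78 °C
Reagents that add atoms: none
Why: Weinreb ketone synthesis: the chelated tetrahedral magnesium adduct cannot over-add and collapses only on the cold neutral quench, which should keep C7 and both β,γ-olefins of the new ketone intact.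

Step 10
Reactants: 17 (5S,6S,8S)-5-(1-bromoethenyl)-11-[(tert-butyldiphenylsilyl)oxy]-6-hydroxy-2,8-dimethyl-7-methylideneundec-1-en-4-one; 18 3-methylbutanal
Product: 19 (4R,5R,6S,8S)-5-(1-bromoethenyl)-11-[(tert-butyldiphenylsilyl)oxy]-4-hydroxy-2,8-dimethyl-7-methylideneundec-1-en-6-yl 3-methylbutanoate
Conditions: SmI2 (30 mol %), 18 (6 equiv), THF, −10 °C
Reagents that add atoms: none
Why: Evans–Tishchenko reduction: the samarium-bound hemiacetal formed from the C6 hydroxyl and isovaleraldehyde transfers hydride intramolecularly to the C8 ketone through a chair-like six-membered transition state, which sets C8 anti to C6 and leaves the isovalerate of the target on O6 in the same operation.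

Step 11
Reactants: 19 (4R,5R,6S,8S)-5-(1-bromoethenyl)-11-[(tert-butyldiphenylsilyl)oxy]-4-hydroxy-2,8-dimethyl-7-methylideneundec-1-en-6-yl 3-methylbutanoate
Product: 20 (1S,3S)-6-[(tert-butyldiphenylsilyl)oxy]-3-methyl-2-methylidene-1-[(2R,3R)-4-methylidene-2-(2-methylprop-2-en-1-yl)-5-oxooxolan-3-yl]hexyl 3-methylbutanoate
Conditions: Pd(PPh3)4 (10 mol %), CO (20 atm), i-Pr2NEt, MeCN, 60 °C
Reagents that add atoms: carbon monoxide, [C-]#[O+]
Why: Carbonylative lactonisation: oxidative addition of zerovalent palladium to the vinyl bromide, CO insertion and capture of the acylpalladium by the C8 hydroxyl close the α-methylene-γ-butyrolactone, cis at C7/C8 because both centres are already fixed, and CO pressure should favour CO insertion over carbopalladation of the 2-methylallyl group.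

Step 12
Reactants: 20 (1S,3S)-6-[(tert-butyldiphenylsilyl)oxy]-3-methyl-2-methylidene-1-[(2R,3R)-4-methylidene-2-(2-methylprop-2-en-1-yl)-5-oxooxolan-3-yl]hexyl 3-methylbutanoate
Product: 21 (3aR,4S,7aR)-5-[(2S)-5-[(tert-butyldiphenylsilyl)oxy]pentan-2-yl]-6-methyl-3-methylidene-2-oxo-2,3,3a,4,7,7a-hexahydro-1-benzofuran-4-yl 3-methylbutanoate
Conditions: RuCl2[1,3-bis(2-methylphenyl)imidazolidin-2-ylidene](=CH-C6H4-2-O-i-Pr) (second-generation Hoveyda–Grubbs type, 20 mol % in portions), toluene (high dilution), 100 °C, argon sparge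
Reagents that add atoms: none
Why: Ring-closing olefin metathesis: the ruthenium alkylidene should form at the less hindered 2-methylallyl olefin, add to the C5 methylidene in a [2+2] step, and the ruthenacyclobutane should revert with loss of ethylene to leave the tetrasubstituted C5=C10 alkene. The closest known reaction type is the closure of 1,6-dienes with two 1,1-disubstituted olefins to tetrasubstituted cyclohexenes by ruthenium catalysts whose N-heterocyclic carbene carries small N-aryl groups. The six-membered carbocycle closes by cycloaddition–cycloreversion between the C10 alkylidene and the C5 methylidene, the two terminal CH2 groups leaving as ethylene. No stereocentre is created: the endocyclic olefin has only one possible geometry, and C4, C6, C7 and C8 are not touched. The step needs chemoselectivity among three 1,1-disubstituted olefins and ring closure in preference to oligomerisation: the electron-poor lactone methylene could only close to a cyclobutene or to a bridgehead olefin and so stays out, while the cis arrangement of the two arms on the lactone ring keeps the reacting olefins close, helped by high dilution and removal of ethylene.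

Step 13
Reactants: 21 (3aR,4S,7aR)-5-[(2S)-5-[(tert-butyldiphenylsilyl)oxy]pentan-2-yl]-6-methyl-3-methylidene-2-oxo-2,3,3a,4,7,7a-hexahydro-1-benzofuran-4-yl 3-methylbutanoate
Product: 22 (3aR,4S,7aR)-5-[(2S)-5-hydroxypentan-2-yl]-6-methyl-3-methylidene-2-oxo-2,3,3a,4,7,7a-hexahydro-1-benzofuran-4-yl 3-methylbutanoate
Conditions: HF·pyridine, pyridine, THF, 0 °C → rt
Reagents that add atoms: none
Why: Fluoride cleaves the primary silyl ether under buffered, non-basic conditions that should leave the isovalerate and the conjugate-acceptor lactone untouched (desilylation).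

Compound list

1 | (S)-citronellal, (3S)-3,7-dimethyloct-6-enal | O=CC[C@@H](C)CCC=C(C)C | starting material
2 | (6S)-8,8-dimethoxy-2,6-dimethyloct-2-ene | COC(OC)C[C@@H](C)CCC=C(C)C | intermediate
3 | (4S)-6,6-dimethoxy-4-methylhexanal | COC(OC)C[C@@H](C)CCC=O | intermediate
4 | (4S)-6,6-dimethoxy-4-methylhexan-1-ol | COC(OC)C[C@@H](C)CCCO | intermediate
5 | tert-butyl{[(4S)-6,6-dimethoxy-4-methylhexyl]oxy}diphenylsilane | COC(OC)C[C@@H](C)CCCO[Si](c1ccccc1)(c1ccccc1)C(C)(C)C | intermediate
6 | (3S)-6-[(tert-butyldiphenylsilyl)oxy]-3-methylhexanal | O=CC[C@@H](C)CCCO[Si](c1ccccc1)(c1ccccc1)C(C)(C)C | intermediate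
7 | (3S)-6-[(tert-butyldiphenylsilyl)oxy]-3-methyl-2-methylidenehexanal | C=C(C=O)[C@@H](C)CCCO[Si](c1ccccc1)(c1ccccc1)C(C)(C)C | intermediate
8 | 3-bromobut-3-enoic acid | C=C(Br)CC(=O)O | starting material
9 | (4S)-4-benzyl-1,3-oxazolidin-2-one | O=C1OC[C@H](Cc2ccccc2)N1 | starting material
10 | 3-bromobut-3-enoyl chloride | C=C(Br)CC(=O)Cl | intermediate
11 | lithium (4S)-4-benzyl-2-oxo-1,3-oxazolidin-3-ide | [Li+].O=C1OC[C@H](Cc2ccccc2)[N-]1 | intermediate
12 | (4S)-4-benzyl-3-(3-bromobut-3-enoyl)-1,3-oxazolidin-2-one | C=C(Br)CC(=O)N1[C@@H](Cc2ccccc2)COC1=O | intermediate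
13 | dibutylboron (Z)-enolate of 12 | CCCCB(CCCC)O/C(=C\C(Br)=C)N1[C@@H](Cc2ccccc2)COC1=O | intermediate
14 | (4S)-4-benzyl-3-[(2S,3S,5S)-2-(1-bromoethenyl)-8-[(tert-butyldiphenylsilyl)oxy]-3-hydroxy-5-methyl-4-methylideneoctanoyl]-1,3-oxazolidin-2-one | O=C1OC[C@H](Cc2ccccc2)N1C(=O)[C@@H](C(Br)=C)[C@H](O)C(=C)[C@@H](C)CCCO[Si](c1ccccc1)(c1ccccc1)C(C)(C)C | intermediate
15 | (2S,3S,5S)-2-(1-bromoethenyl)-8-[(tert-butyldiphenylsilyl)oxy]-3-hydroxy-N-methoxy-N,5-dimethyl-4-methylideneoctanamide | CON(C)C(=O)[C@@H](C(Br)=C)[C@H](O)C(=C)[C@@H](C)CCCO[Si](c1ccccc1)(c1ccccc1)C(C)(C)C | intermediate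
16 | (2-methylprop-2-en-1-yl)magnesium chloride | C=C(C)C[Mg]Cl | starting material
17 | (5S,6S,8S)-5-(1-bromoethenyl)-11-[(tert-butyldiphenylsilyl)oxy]-6-hydroxy-2,8-dimethyl-7-methylideneundec-1-en-4-one | C=C(C)CC(=O)[C@@H](C(Br)=C)[C@H](O)C(=C)[C@@H](C)CCCO[Si](c1ccccc1)(c1ccccc1)C(C)(C)C | intermediate
18 | 3-methylbutanal (isovaleraldehyde) | CC(C)CC=O | starting material
19 | (4R,5R,6S,8S)-5-(1-bromoethenyl)-11-[(tert-butyldiphenylsilyl)oxy]-4-hydroxy-2,8-dimethyl-7-methylideneundec-1-en-6-yl 3-methylbutanoate | C=C(C)C[C@@H](O)[C@@H](C(Br)=C)[C@H](OC(=O)CC(C)C)C(=C)[C@@H](C)CCCO[Si](c1ccccc1)(c1ccccc1)C(C)(C)C | intermediate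
20 | (1S,3S)-6-[(tert-butyldiphenylsilyl)oxy]-3-methyl-2-methylidene-1-[(2R,3R)-4-methylidene-2-(2-methylprop-2-en-1-yl)-5-oxooxolan-3-yl]hexyl 3-methylbutanoate | C=C1C(=O)O[C@H](CC(C)=C)[C@@H]1[C@H](OC(=O)CC(C)C)C(=C)[C@@H](C)CCCO[Si](c1ccccc1)(c1ccccc1)C(C)(C)C | intermediate
21 | (3aR,4S,7aR)-5-[(2S)-5-[(tert-butyldiphenylsilyl)oxy]pentan-2-yl]-6-methyl-3-methylidene-2-oxo-2,3,3a,4,7,7a-hexahydro-1-benzofuran-4-yl 3-methylbutanoate | C=C1C(=O)O[C@@H]2CC(C)=C([C@@H](C)CCCO[Si](c3ccccc3)(c3ccccc3)C(C)(C)C)[C@@H](OC(=O)CC(C)C)[C@H]12 | intermediate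
22 | (3aR,4S,7aR)-5-[(2S)-5-hydroxypentan-2-yl]-6-methyl-3-methylidene-2-oxo-2,3,3a,4,7,7a-hexahydro-1-benzofuran-4-yl 3-methylbutanoate | C=C1C(=O)O[C@@H]2CC(C)=C([C@@H](C)CCCO)[C@@H](OC(=O)CC(C)C)[C@H]12 | target

Total step count: 13. Longest linear sequence: 12 steps (steps 1–5 and 7–13, from (S)-citronellal).

Steps most likely to fail

Step 12 (ring-closing metathesis). The decisive [2+2] between the disubstituted ruthenium alkylidene at C10 and the C5 methylidene, which is flanked by the branched C4 and the acyloxy-bearing C6, may be too slow, so that catalyst decay, double-bond migration and intermolecular metathesis take over. The fallback runs the metathesis on a free allylic alcohol, which is less encumbered and benefits from hydroxyl assistance, and acylates last. It sets out from 17. Directed anti reduction with Me4NBH(OAc)3 in MeCN/AcOH at −30 °C (Evans–Saksena reduction) should give the bromovinyl anti-diol F1. Carbonylative lactonisation as in step 11 should engage the less hindered C8 hydroxyl and give the hydroxy lactone diene F2. Ring-closing metathesis with the ruthenium catalyst of step 12 should give the bicyclic hydroxy lactone F3. Acylation with isovaleric anhydride, Et3N and DMAP (cat.) in CH2Cl2 comes back to the route at 21.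

Step 11 (carbonylative lactonisation). Before CO inserts, the vinylpalladium species may add across the 2-methylallyl olefin (5-exo carbopalladation), and zerovalent palladium may ionise the allylic isovalerate at C6. The fallback uses no palladium and sets out from 19. Nozaki–Hiyama–Kishi hydroxymethylation (CrCl2, NiCl2 cat., monomeric formaldehyde, DMF/THF) should turn the vinyl bromide into the allylic alcohol of the 2-methylidene-1,4-diol F4. MnO2 in CH2Cl2 then oxidises the allylic primary alcohol to the enal, whose lactol with the C8 hydroxyl is oxidised on to the lactone; this comes back to the route at 20.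

Step 9 (ketone formation). The strongly basic allylic Grignard reagent may enolise the amide at C7 (epimerisation), and the magnesium aldolate or the product may undergo retro-aldol cleavage or migration of a β,γ-double bond into conjugation. The fallback avoids the free β-hydroxy ketone and step 10, and sets out from 15. Acylation of the C6 hydroxyl with isovaleryl chloride and pyridine gives the ester amide F5. Reduction of the Weinreb amide with Cp2Zr(H)Cl in THF gives the aldehyde F6. Addition of B-(2-methylallyl)diisopinocampheylborane, made from (+)-B-methoxydiisopinocampheylborane and 16, at −78 °C with non-basic work-up should deliver the 8R alcohol under reagent control; this comes back to the route at 19.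

Further compounds

F1 | step 12 | (4R,5R,6S,8S)-5-(1-bromoethenyl)-11-[(tert-butyldiphenylsilyl)oxy]-2,8-dimethyl-7-methylideneundec-1-ene-4,6-diol | C=C(C)C[C@@H](O)[C@@H](C(Br)=C)[C@H](O)C(=C)[C@@H](C)CCCO[Si](c1ccccc1)(c1ccccc1)C(C)(C)C
F2 | step 12 | (4S,5R)-4-[(1S,3S)-6-[(tert-butyldiphenylsilyl)oxy]-1-hydroxy-3-methyl-2-methylidenehexyl]-3-methylidene-5-(2-methylprop-2-en-1-yl)oxolan-2-one | C=C1C(=O)O[C@H](CC(C)=C)[C@@H]1[C@H](O)C(=C)[C@@H](C)CCCO[Si](c1ccccc1)(c1ccccc1)C(C)(C)C
F3 | step 12 | (3aS,4S,7aR)-5-[(2S)-5-[(tert-butyldiphenylsilyl)oxy]pentan-2-yl]-4-hydroxy-6-methyl-3-methylidene-3a,4,7,7a-tetrahydro-1-benzofuran-2(3H)-one | C=C1C(=O)O[C@@H]2CC(C)=C([C@@H](C)CCCO[Si](c3ccccc3)(c3ccccc3)C(C)(C)C)[C@@H](O)[C@H]12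
F4 | step 11 | (4R,5R,6S,8S)-11-[(tert-butyldiphenylsilyl)oxy]-4-hydroxy-5-(3-hydroxyprop-1-en-2-yl)-2,8-dimethyl-7-methylideneundec-1-en-6-yl 3-methylbutanoate | C=C(C)C[C@@H](O)[C@@H](C(CO)=C)[C@H](OC(=O)CC(C)C)C(=C)[C@@H](C)CCCO[Si](c1ccccc1)(c1ccccc1)C(C)(C)C
F5 | step 9 | (2S,3S,5S)-2-(1-bromoethenyl)-8-[(tert-butyldiphenylsilyl)oxy]-1-[methoxy(methyl)amino]-5-methyl-4-methylidene-1-oxooctan-3-yl 3-methylbutanoate | CON(C)C(=O)[C@@H](C(Br)=C)[C@H](OC(=O)CC(C)C)C(=C)[C@@H](C)CCCO[Si](c1ccccc1)(c1ccccc1)C(C)(C)C
F6 | step 9 | (2S,3S,5S)-2-(1-bromoethenyl)-8-[(tert-butyldiphenylsilyl)oxy]-5-methyl-4-methylidene-1-oxooctan-3-yl 3-methylbutanoate | O=C[C@@H](C(Br)=C)[C@H](OC(=O)CC(C)C)C(=C)[C@@H](C)CCCO[Si](c1ccccc1)(c1ccccc1)C(C)(C)C
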